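**Assumption:** compounds 1, 8, 17 and 22 are taken as purchasable. The tetrahydropyranyl (THP) acetal carbon is racemic throughout, which has no consequence because the oligomers have no other stereocentre and never carry more than one THP group.

**Points set right in the design:**
- The heptamer connectivity was re-derived ring by ring from the target. The dodeca-aldehyde 35 and the dodecaphenol 37 have exactly that skeleton, and no skeletal correction was needed.
- In every ring the two formyl groups are meta to each other. A formate formed early on a ring therefore gives no help to the migration at its neighbour. Each of the twelve migrations must rest on the ether oxygen ortho or para to it, and the formates are kept until the oxidant is destroyed.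
- The five spectator hydroxyls are carried as benzyl ethers instead of methyl ethers. The last step is then a neutral hydrogenolysis rather than a boron tribromide treatment of a dodecaphenol.
- The ring E monomer is made by fluorine-directed metalation of 8, since direct fluorination of 3,5-dimethylphenol would give ortho/para mixtures. The ring C monomer is made by double ortho-formylation of 17 instead of benzylic oxidation.

## Structural features

The target is a linear heptamer of benzene rings, A to G, joined only by six diaryl ether oxygens and carrying seventeen free phenolic hydroxyls. It has no stereocentre and no stereogenic axis, so no stereocentres stand next to each other and nothing has to be controlled in three dimensions. Ring A is a 2,4,6-trihydroxyphenyl group bound through C1; rings B, D and F are 3,5-dihydroxy-1,4-phenylene units; ring C (3,4,5-trihydroxy) and ring E (3,5-dihydroxy) are 1,2-phenylene units; ring G is a 3,4,5-trihydroxyphenyl end group. Each ether oxygen joins a crowded carbon of one ring (C1 of ring A, C4 of rings B, D and F, C2 of rings C and E, each flanked on both sides by oxygen-bearing carbons) to C1 of the next ring towards G. The free polyphenol is the fragile part: the pyrogallol units of rings C and G and the phloroglucinol-type rings are oxidised easily by air in base or by electrophilic oxidants, and aryl ethers of phloroglucinol-type rings are sensitive to strong acid in nucleophilic solvents. The real difficulty is making six hindered ethers between very electron-rich rings while placing seventeen oxygens in a defined pattern. The key step exploits the fact that in each of rings A to F two hydroxyl-bearing carbons lie ortho or para to the crowded ether carbon (C2 and C6 of ring A; C3 and C5 of rings B, D and F; C3 ortho and C5 para in rings C and E). A formyl group on these twelve carbons first activates the ether carbon for fluoride displacement and is then converted into the hydroxyl by aryl migration to oxygen.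

## Logic of the disconnections

38 from 37. The five O–CH2Ph bonds are cut: one on the 4-oxygen of ring A, one on the 4-oxygen of ring C and three on ring G. Benzyl keeps the most oxidisable patterns masked until a reductive, neutral last step. The forward step must remove all five groups without losing the polar product on the catalyst support.

37 from 35 through 36. The twelve aryl C–O bonds at C2/C6 of ring A and C3/C5 of rings B to F are traced back to twelve aryl C–CHO bonds. This puts the whole oxygenation pattern of six rings into one late operation on an electron-poor, robust substrate. The forward step demands aryl rather than hydride migration at all twelve sites and no free phenol while oxidant is present.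

35 from 34 and 7. The bond between C1 of ring A and the oxygen on C1 of ring B is cut. The carbon is flanked by two formyl groups, so the ether can be made by uncatalysed fluoride displacement. The forward step needs the phenoxide of 34 to attack only the fluorinated carbon of 7 and none of the five activated ether carbons already in 34.

34 from 32 and 6 through 33. The bond between C4 of ring B and the oxygen on C1 of ring C is cut. The chain grows from the G end because the nucleophilic oxygen then sits on the chain and the electrophile is a monomer whose own phenol is masked, so neither partner can self-condense. The forward step needs a masking group that survives carbonate and leaves under conditions harmless to aldehydes and activated ethers; the THP acetal meets this.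

32 from 30 and 21 through 31. The bond between C2 of ring C and the oxygen on C1 of ring D is cut. The fluorine of 21 is activated by an ortho and a para formyl group. The forward step must displace fluoride and not the benzyloxy group that sits between the two formyl groups.

30 from 28 and 6 through 29. The bond between C4 of ring D and the oxygen on C1 of ring E is cut. It is the same operation as for ring B and reuses the same monomer. The nucleophile here has an ortho aryloxy group, so a tri-ortho-substituted ether must form.

28 from 26 and 16 through 27. The bond between C2 of ring E and the oxygen on C1 of ring F is cut. Ortho/para diformyl activation makes this the easiest displacement of the series.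

26 from 24 and 6 through 25. The bond between C4 of ring F and the oxygen of ring G is cut. The nucleophile is the simple electron-rich phenol 24, so the sequence starts with its most reliable coupling.

6 and 7 from 5; 5 from 3 through 4; 3 from 2; 2 from 1. The two aldehyde carbons are traced back to methyl groups through benzal dibromides, and the O-substituent of 6 or 7 is attached last. One intermediate, 5, serves rings A, B, D and F. The phenol must be an ester during radical bromination, the hydrolysis must be free of base so that fluorine is kept, and the acetal of 6 must be put on under acid so that no phenoxide meets the activated fluoride.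

16 from 15; 15 from 13 through 14; 13 from 12; 12 from 11; 11 from 8 through 9 and 10. The same benzylic oxidation logic is applied to the ring E isomer. Its phenol oxygen is introduced ortho to fluorine by metalation, which fixes the regiochemistry. The forward step needs ring metalation, not benzylic metalation.

21 from 20; 20 from 19; 19 from 18; 18 from 17. Here both formyl carbons are ortho to an oxygen, so they are cut back to C–H bonds of a phenol (double ortho-formylation). The hydroxyl between them becomes the benzyl-protected spectator; the methoxy oxygen next to fluorine becomes the chain-extending oxygen after demethylation and selective acetalisation. The forward steps need differentiation of two hydroxyls, which their very different environments provide.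

24 from 22 through 23. The aryl C–O bond is traced to an aryl C–CHO bond, a one-site rehearsal of the key step on a purchasable aldehyde.

## Other disconnections considered

Alternative 1: The cut runs through ring D, at the two C–C bonds that join each hydroxyl carbon (C3, C5) to its ester-bearing neighbour (C2, C6).
- Forward key step: the sodium enolate of the dimethyl 3-aryloxyglutaconate A2 (C2–C1–C6 of ring D, with rings A to C on the C1 oxygen) would be C-acylated twice by the aryloxymalonyl dichloride A3 (C3–C4–C5, with rings E to G on the C4 oxygen). Enolisation would give the dihydroxy diester A1; ester hydrolysis, decarboxylation and cleavage of fifteen methyl ethers would follow.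
- In its favour: the union is convergent (three rings plus three rings), the congested interior ring is formed with both ether oxygens already in place, and the hydroxyls of ring D arise at the right oxidation level with no oxidant.
- Against it here: an α-aryloxy malonyl chloride loses HCl easily to an aryloxyketene, and O-acylation of the dienolate competes. Both halves contain diaryl ethers between electron-rich, doubly ortho-substituted rings with no activating group, so each needs a hindered copper-mediated Ullmann coupling. The end game needs two ester removals and a fifteen-fold BBr3 demethylation in the presence of acid-sensitive phloroglucinol-type ethers.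
- Comparison: structurally it solves one ring of seven, whereas the formyl plan addresses six hindered ethers and twelve hydroxyls together. Mechanistically it relies on one double Claisen-type acylation of uncertain C/O selectivity instead of twelve repeats of one dependable migration. In step economy it needs two or three steps after the key step against one. Its convergence is a real advantage over the strictly linear chain growth chosen here, and no operation has to succeed twelve times on one molecule.

Alternative 2: Ring C is cut at the bond between its two ether carbons and at the bond between its C–H carbon and the neighbouring oxygen-bearing carbon that becomes a free phenol.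
- Forward key step: heating the cyclobutenone A5 (rings D to G) would open it to a vinylketene. This adds the aryloxyacetylene A6 (rings A and B) in a [2+2] sense; four-electron ring opening and six-electron closure then give the phenol A4 (Danheiser benzannulation).
- In its favour: the step is neutral and reagent-free, pericyclic regiocontrol places all five oxygens of the most substituted ring unambiguously, the union is convergent (two rings plus four), and an aryloxyacetylene cannot lose ketene by the retro-ene path open to alkyl ynol ethers.
- Against it here: A5 needs a regioselective reduction and methylation of an unsymmetrical four-membered precursor, a hindered aryloxyacetylene is delicate to prepare, four unactivated diaryl ethers in the fragments again need Ullmann couplings, and sixteen methyl ethers must be cleaved at the end.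
- Comparison: it equals the chosen plan in what follows the key step (one global dealkylation). It is better in that its key step exposes an electron-rich oligomer to no excess oxidant. It is weaker in that it solves ring C only and leaves the other hindered ethers to couplings that the formyl groups make unnecessary.

Alternative 3: Ring G is cut at three C–C bonds: carbene carbon to alkyne, alkyne to CO carbon, and CO carbon to vinyl terminus.
- Forward key step: the zerovalent chromium carbene complex A8, (CO)5Cr=C(OAr)CH=CHOEt with rings A to F as the aryloxy group, would react with ethoxyacetylene A9 and one CO ligand (Dötz benzannulation) to give the 3,5-diethoxy-4-hydroxyphenyl ether A7.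
- In its favour: the 3,5-dialkoxy-4-hydroxy pattern follows from the usual regiochemistry of a terminal alkyne, the conditions are mild, and one dealkylation follows.
- Against it here: ring G is the one ring that can be bought ready-made as a 3,4,5-trialkoxyphenol. The carbene must be built on a six-ring phenol whose hydroxyl is flanked by two methoxy groups. Ynol ethers tend to insert without CO incorporation. A stoichiometric chromium reagent would be spent at the most valuable stage, and all six hindered ethers would still have to be made beforehand without activation.
- Comparison: it equals the chosen plan in the number of steps after the key step (one). It is inferior in structure (it builds the simplest ring), in mechanism (competing insertion pathways) and in step economy (a fully linear, unactivated assembly of rings A to F).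

Key step: step 22

## Route

Step 1
Reactants: 1 4-fluoro-3,5-dimethylphenol
Product: 2 4-fluoro-3,5-dimethylphenyl acetate
Conditions: Ac2O, pyridine, DMAP (cat.), CH2Cl2, rt
Reagents that add atoms: acetic anhydride CC(=O)OC(C)=O
Why: Simple O-acylation; the ester lowers the electron density of the ring so that the following radical bromination occurs at the methyl groups and not on the ring.

Step 2
Reactants: 2 4-fluoro-3,5-dimethylphenyl acetate
Product: 3 3,5-bis(dibromomethyl)-4-fluorophenyl acetate
Conditions: NBS (4.4 equiv), AIBN (cat.), PhCF3, hν, reflux
Reagents that add atoms: N-bromosuccinimide O=C1CCC(=O)N1Br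
Why: Wohl–Ziegler benzylic bromination; two bromines per methyl group are introduced readily, whereas a third is slow for steric and polar reasons, and the small ortho fluorine does not hinder the benzylic radicals.

Step 3
Reactants: 3 3,5-bis(dibromomethyl)-4-fluorophenyl acetate
Product: 5 2-fluoro-5-hydroxyisophthalaldehyde, via 4-fluoro-3,5-diformylphenyl acetate 4 (not isolated)
Conditions: AgNO3, THF/H2O, 50 °C; then 2 M H2SO4, 60 °C
Reagents that add atoms: water O
Why: Silver-assisted solvolysis of the two benzal dibromides gives the dialdehyde without any base that could displace the now doubly activated fluoride; acid-catalysed hydrolysis of the aryl acetate in the same flask frees the phenol.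

Step 4
Reactants: 5 2-fluoro-5-hydroxyisophthalaldehyde
Product: 6 2-fluoro-5-(tetrahydro-2H-pyran-2-yloxy)isophthalaldehyde (racemic acetal; monomer for rings B, D and F)
Conditions: 3,4-dihydro-2H-pyran, PPTS (cat.), CH2Cl2, rt
Reagents that add atoms: 3,4-dihydro-2H-pyran C1CCOC=C1
Why: Acid-catalysed addition of the phenol to the enol ether (tetrahydropyranylation); no phenoxide is formed, so the activated fluoride cannot be attacked by another molecule, and the new acetal carbon is racemic and of no consequence.

Step 5
Reactants: 5 2-fluoro-5-hydroxyisophthalaldehyde
Product: 7 5-(benzyloxy)-2-fluoroisophthalaldehyde (ring A monomer)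
Conditions: BnBr, K2CO3, acetone, rt
Reagents that add atoms: benzyl bromide BrCc1ccccc1
Why: Williamson etherification; at room temperature alkylation of the phenoxide by benzyl bromide is much faster than fluoride displacement, which needs heating in a dipolar aprotic solvent.

Step 6
Reactants: 8 1-fluoro-2,4-dimethylbenzene
Product: 11 2-fluoro-3,5-dimethylphenol, via 2-fluoro-3,5-dimethylphenylpotassium 9 (not isolated), via dimethyl (2-fluoro-3,5-dimethylphenyl)boronate 10 (not isolated)
Conditions: n-BuLi, KOt-Bu, THF, −78 °C; B(OMe)3, −78 °C to rt; then AcOH, 30% H2O2, 0 °C to rt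
Reagents that add atoms: hydrogen peroxide OO
Why: Fluorine-directed ring metalation with the n-BuLi/KOt-Bu superbase at the only C–H ortho to fluorine (this mixed base prefers that site over benzylic positions), boronate formation, and oxidative aryl shift from boron to oxygen; the low temperature suppresses aryne formation.

Step 7
Reactants: 11 2-fluoro-3,5-dimethylphenol
Product: 12 2-fluoro-3,5-dimethylphenyl acetate
Conditions: Ac2O, pyridine, DMAP (cat.), CH2Cl2, rt
Reagents that add atoms: acetic anhydride CC(=O)OC(C)=O
Why: O-acylation, for the same reason as in step 1.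

Step 8
Reactants: 12 2-fluoro-3,5-dimethylphenyl acetate
Product: 13 3,5-bis(dibromomethyl)-2-fluorophenyl acetate
Conditions: NBS (4.4 equiv), AIBN (cat.), PhCF3, hν, reflux
Reagents that add atoms: N-bromosuccinimide O=C1CCC(=O)N1Br
Why: Wohl–Ziegler bromination to the two benzal dibromides, as in step 2; the deactivated acetoxy-fluoro ring resists nuclear bromination.

Step 9
Reactants: 13 3,5-bis(dibromomethyl)-2-fluorophenyl acetate
Product: 15 4-fluoro-5-hydroxyisophthalaldehyde, via 2-fluoro-3,5-diformylphenyl acetate 14 (not isolated)
Conditions: AgNO3, THF/H2O, 50 °C; then 2 M H2SO4, 60 °C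
Reagents that add atoms: water O
Why: Silver-assisted hydrolysis of the benzal dibromides and acid hydrolysis of the acetate, base-free so that the fluorine ortho and para to the new formyl groups is retained.

Step 10
Reactants: 15 4-fluoro-5-hydroxyisophthalaldehyde
Product: 16 4-fluoro-5-(tetrahydro-2H-pyran-2-yloxy)isophthalaldehyde (racemic acetal; ring E monomer)
Conditions: 3,4-dihydro-2H-pyran, PPTS (cat.), CH2Cl2, rt
Reagents that add atoms: 3,4-dihydro-2H-pyran C1CCOC=C1
Why: Tetrahydropyranylation under acid catalysis, as in step 4.

Step 11
Reactants: 17 3-fluoro-4-methoxyphenol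
Product: 18 4-fluoro-2-hydroxy-5-methoxyisophthalaldehyde
Conditions: hexamethylenetetramine (4 equiv), TFA, 90 °C; then 3 M HCl, 60 °C
Reagents that add atoms: hexamethylenetetramine C1N2CN3CN1CN(C2)C3; water O
Why: Duff formylation in trifluoroacetic acid, which is known to formylate both positions ortho to the hydroxyl of para-substituted phenols (the para position is blocked by methoxy); hydrolysis of the benzyliminium intermediates gives the dialdehyde.

Step 12
Reactants: 18 4-fluoro-2-hydroxy-5-methoxyisophthalaldehyde
Product: 19 4-fluoro-2,5-dihydroxyisophthalaldehyde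
Conditions: BBr3, CH2Cl2, −78 °C to 0 °C; H2O
Reagents that add atoms: none
Why: Lewis-acid cleavage of the aryl methyl ether (boron coordination, bromide attack on methyl); the chelated hydroxy dialdehyde and the aryl fluoride are expected to tolerate the reagent at low temperature.

Step 13
Reactants: 19 4-fluoro-2,5-dihydroxyisophthalaldehyde
Product: 20 4-fluoro-2-hydroxy-5-(tetrahydro-2H-pyran-2-yloxy)isophthalaldehyde (racemic acetal)
Conditions: 3,4-dihydro-2H-pyran (1.1 equiv), PPTS (cat.), CH2Cl2, 0 °C to rt
Reagents that add atoms: 3,4-dihydro-2H-pyran C1CCOC=C1
Why: Tetrahydropyranylation should take the free C5 hydroxyl; the C2 hydroxyl is hydrogen-bonded to both flanking formyl groups and sterically shielded, so its acetal is disfavoured both kinetically and thermodynamically.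

Step 14
Reactants: 20 4-fluoro-2-hydroxy-5-(tetrahydro-2H-pyran-2-yloxy)isophthalaldehyde
Product: 21 2-(benzyloxy)-4-fluoro-5-(tetrahydro-2H-pyran-2-yloxy)isophthalaldehyde (racemic acetal; ring C monomer)
Conditions: BnBr, K2CO3, DMF, rt to 40 °C
Reagents that add atoms: benzyl bromide BrCc1ccccc1
Why: Williamson benzylation of the remaining phenol; its phenoxide, hindered and delocalised into two formyl groups, is a poor SNAr nucleophile, so the fluoride is kept, and the THP acetal is stable to carbonate.

Step 15
Reactants: 22 3,4,5-tris(benzyloxy)benzaldehyde
Product: 24 3,4,5-tris(benzyloxy)phenol, via 3,4,5-tris(benzyloxy)phenyl formate 23 (not isolated)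
Conditions: mCPBA, CH2Cl2, rt; then K2CO3 (cat.), MeOH, rt
Reagents that add atoms: 3-chloroperoxybenzoic acid OOC(=O)c1cccc(Cl)c1
Why: Dakin-type Baeyer–Villiger oxidation; the para benzyloxy group ensures aryl migration, and mild methanolysis of the formate gives the phenol.

Step 16
Reactants: 24 3,4,5-tris(benzyloxy)phenol; 6 2-fluoro-5-(tetrahydro-2H-pyran-2-yloxy)isophthalaldehyde
Product: 26 FG phenol (5-hydroxy-2-[3,4,5-tris(benzyloxy)phenoxy]isophthalaldehyde), via FG THP ether 25 (not isolated)
Conditions: K2CO3, 4 Å MS, DMSO, 60 °C; then 2 M HCl, THF, rt
Reagents that add atoms: none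
Why: SNAr: the phenoxide adds to the fluorine-bearing carbon, the Meisenheimer intermediate is stabilised by the two ortho formyl groups, and fluoride leaves; dilute acid then hydrolyses the THP acetal, leaving benzyl ethers, aldehydes and the new diaryl ether untouched.

Step 17
Reactants: 26 FG phenol; 16 4-fluoro-5-(tetrahydro-2H-pyran-2-yloxy)isophthalaldehyde
Product: 28 EFG phenol (5-hydroxy-4-{3,5-diformyl-4-[3,4,5-tris(benzyloxy)phenoxy]phenoxy}isophthalaldehyde), via EFG THP ether 27 (not isolated)
Conditions: K2CO3, 4 Å MS, DMSO, 60 °C; then 2 M HCl, THF, rt
Reagents that add atoms: none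
Why: SNAr at a fluorine activated by an ortho and a para formyl group, the most reactive electrophile of the series, which offsets the lower nucleophilicity of the diformylphenoxide; the THP acetal is then cleaved by acid.

Step 18
Reactants: 28 EFG phenol; 6 2-fluoro-5-(tetrahydro-2H-pyran-2-yloxy)isophthalaldehyde
Product: 30 DEFG phenol (tetramer hexa-aldehyde), via DEFG THP ether 29 (not isolated)
Conditions: K2CO3, 4 Å MS, DMSO, 60 °C; then 2 M HCl, THF, rt
Reagents that add atoms: none
Why: SNAr as in step 16; fluoride is a far better nucleofuge than the aryloxy groups on the internal activated carbons, which should keep the existing ethers intact at this temperature; acid then removes the THP group.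

Step 19
Reactants: 30 DEFG phenol; 21 2-(benzyloxy)-4-fluoro-5-(tetrahydro-2H-pyran-2-yloxy)isophthalaldehyde
Product: 32 CDEFG phenol (pentamer octa-aldehyde), via CDEFG THP ether 31 (not isolated)
Conditions: K2CO3, 4 Å MS, DMSO, 60 °C; then 2 M HCl, THF, rt
Reagents that add atoms: none
Why: SNAr at the fluorine ortho and para to formyl groups; the benzyloxy group between the two formyl groups is also on an activated carbon but is a much poorer leaving group than fluoride, so substitution should occur at fluorine only; acid then removes the THP group.

Step 20
Reactants: 32 CDEFG phenol; 6 2-fluoro-5-(tetrahydro-2H-pyran-2-yloxy)isophthalaldehyde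
Product: 34 BCDEFG phenol (hexamer deca-aldehyde), via BCDEFG THP ether 33 (not isolated)
Conditions: K2CO3, 4 Å MS, DMSO, 60 °C; then 2 M HCl, THF, rt
Reagents that add atoms: none
Why: SNAr as in steps 16 and 18, here forming a tri-ortho-substituted diaryl ether, which addition–elimination tolerates; acid hydrolysis of the THP acetal exposes the last nucleophilic hydroxyl.

Step 21
Reactants: 34 BCDEFG phenol; 7 5-(benzyloxy)-2-fluoroisophthalaldehyde
Product: 35 heptamer dodeca-aldehyde with five benzyl ethers
Conditions: K2CO3, 4 Å MS, DMSO, 60 °C
Reagents that add atoms: none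
Why: Final SNAr of the chain phenoxide on the 2,6-diformyl-activated fluoride of the ring A monomer; no protecting group is needed on this last unit.

Step 22
Reactants: 35 heptamer dodeca-aldehyde with five benzyl ethers
Product: 37 heptamer dodecaphenol with five benzyl ethers, via heptamer dodecaformate 36 (not isolated)
Conditions: mCPBA (excess), CH2Cl2, 0 °C to 35 °C; aq. Na2S2O3; then Et3N (cat.), degassed MeOH, 0 °C, Ar
Reagents that add atoms: 3-chloroperoxybenzoic acid OOC(=O)c1cccc(Cl)c1
Why: Each aldehyde adds the peracid to give a tetrahedral Criegee adduct, whose aryl group shifts from carbon to the peroxide oxygen as 3-chlorobenzoate leaves, giving an aryl formate; once the peracid is destroyed, amine-catalysed transesterification with methanol releases the twelve phenols and methyl formate. The closest known reaction is the Baeyer–Villiger (Dakin-type) oxidation of ortho- or para-aryloxy- and alkoxy-benzaldehydes to phenols through their formates, here used twelve times on one substrate. No ring is closed and no stereocentre is formed, so the only selectivity required is aryl over hydride migration at every site. This is secured by the ether oxygen ortho or para to each migrating carbon (the aryloxy oxygen of the ring's own crowded ether carbon in rings A, B, D, E and F; an aryloxy and a benzyloxy oxygen in ring C), whose lone pair stabilises the electron-poor migrating terminus. Because the two formyl groups of each ring are meta to each other, an early formate does not help its neighbour, so each site relies on that oxygen alone. Keeping the products as formates until the oxidant is gone holds rings A to F moderately electron-poor and protects them from hydroxylation or quinone formation. The benzyl ethers and the six diaryl ethers are inert to the peracid, and the tris(benzyloxy)phenyl ring G, the most oxidisable site, limits the excess and the temperature that can be used.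

Step 23
Reactants: 37 heptamer dodecaphenol with five benzyl ethers
Product: 38 CNP0351377.0 (heptamer with seventeen free hydroxyls)
Conditions: H2 (1 atm), 10% Pd/C, THF/MeOH, rt
Reagents that add atoms: none
Why: Hydrogenolysis of the five benzyl aryl ethers under neutral, reducing conditions; diaryl ethers and phenols are inert, and the air-sensitive product is obtained by filtration and evaporation under inert gas.

## Compound list

1 | 4-fluoro-3,5-dimethylphenol | Cc1cc(O)cc(C)c1F | starting material
2 | 4-fluoro-3,5-dimethylphenyl acetate | CC(=O)Oc1cc(C)c(F)c(C)c1 | intermediate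
3 | 3,5-bis(dibromomethyl)-4-fluorophenyl acetate | CC(=O)Oc1cc(C(Br)Br)c(F)c(C(Br)Br)c1 | intermediate
4 | 4-fluoro-3,5-diformylphenyl acetate | CC(=O)Oc1cc(C=O)c(F)c(C=O)c1 | intermediate (not isolated)
5 | 2-fluoro-5-hydroxyisophthalaldehyde | O=Cc1cc(O)cc(C=O)c1F | intermediate
6 | 2-fluoro-5-(tetrahydro-2H-pyran-2-yloxy)isophthalaldehyde, racemic | O=Cc1cc(OC2CCCCO2)cc(C=O)c1F | intermediate
7 | 5-(benzyloxy)-2-fluoroisophthalaldehyde | O=Cc1cc(OCc2ccccc2)cc(C=O)c1F | intermediate
8 | 1-fluoro-2,4-dimethylbenzene | Cc1ccc(F)c(C)c1 | starting material
9 | 2-fluoro-3,5-dimethylphenylpotassium | Cc1cc(C)c(F)c([K])c1 | intermediate (not isolated)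
10 | dimethyl (2-fluoro-3,5-dimethylphenyl)boronate | COB(OC)c1cc(C)cc(C)c1F | intermediate (not isolated)
11 | 2-fluoro-3,5-dimethylphenol | Cc1cc(C)c(F)c(O)c1 | intermediate
12 | 2-fluoro-3,5-dimethylphenyl acetate | CC(=O)Oc1cc(C)cc(C)c1F | intermediate
13 | 3,5-bis(dibromomethyl)-2-fluorophenyl acetate | CC(=O)Oc1cc(C(Br)Br)cc(C(Br)Br)c1F | intermediate
14 | 2-fluoro-3,5-diformylphenyl acetate | CC(=O)Oc1cc(C=O)cc(C=O)c1F | intermediate (not isolated)
15 | 4-fluoro-5-hydroxyisophthalaldehyde | O=Cc1cc(O)c(F)c(C=O)c1 | intermediate
16 | 4-fluoro-5-(tetrahydro-2H-pyran-2-yloxy)isophthalaldehyde, racemic | O=Cc1cc(OC2CCCCO2)c(F)c(C=O)c1 | intermediate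
17 | 3-fluoro-4-methoxyphenol | COc1ccc(O)cc1F | starting material
18 | 4-fluoro-2-hydroxy-5-methoxyisophthalaldehyde | COc1cc(C=O)c(O)c(C=O)c1F | intermediate
19 | 4-fluoro-2,5-dihydroxyisophthalaldehyde | O=Cc1cc(O)c(F)c(C=O)c1O | intermediate
20 | 4-fluoro-2-hydroxy-5-(tetrahydro-2H-pyran-2-yloxy)isophthalaldehyde, racemic | O=Cc1cc(OC2CCCCO2)c(F)c(C=O)c1O | intermediate
21 | 2-(benzyloxy)-4-fluoro-5-(tetrahydro-2H-pyran-2-yloxy)isophthalaldehyde, racemic | O=Cc1cc(OC2CCCCO2)c(F)c(C=O)c1OCc1ccccc1 | intermediate
22 | 3,4,5-tris(benzyloxy)benzaldehyde | O=Cc1cc(OCc2ccccc2)c(OCc2ccccc2)c(OCc2ccccc2)c1 | starting material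
23 | 3,4,5-tris(benzyloxy)phenyl formate | O=COc1cc(OCc2ccccc2)c(OCc2ccccc2)c(OCc2ccccc2)c1 | intermediate (not isolated)
24 | 3,4,5-tris(benzyloxy)phenol | Oc1cc(OCc2ccccc2)c(OCc2ccccc2)c(OCc2ccccc2)c1 | intermediate
25 | FG THP ether: 5-(tetrahydro-2H-pyran-2-yloxy)-2-[3,4,5-tris(benzyloxy)phenoxy]isophthalaldehyde, racemic | C8CCCC(O8)Oc1cc(C=O)c(Oc2cc(OCc6ccccc6)c(OCc6ccccc6)c(OCc6ccccc6)c2)c(C=O)c1 | intermediate (not isolated)
26 | FG phenol: 5-hydroxy-2-[3,4,5-tris(benzyloxy)phenoxy]isophthalaldehyde | Oc1cc(C=O)c(Oc2cc(OCc6ccccc6)c(OCc6ccccc6)c(OCc6ccccc6)c2)c(C=O)c1 | intermediate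
27 | EFG THP ether: the THP ether of 28 at its ring E hydroxyl, racemic | C8CCCC(O8)Oc1cc(C=O)cc(C=O)c1Oc2cc(C=O)c(Oc3cc(OCc6ccccc6)c(OCc6ccccc6)c(OCc6ccccc6)c3)c(C=O)c2 | intermediate (not isolated)
28 | EFG phenol: 5-hydroxy-4-{3,5-diformyl-4-[3,4,5-tris(benzyloxy)phenoxy]phenoxy}isophthalaldehyde | Oc1cc(C=O)cc(C=O)c1Oc2cc(C=O)c(Oc3cc(OCc6ccccc6)c(OCc6ccccc6)c(OCc6ccccc6)c3)c(C=O)c2 | intermediate
29 | DEFG THP ether: the THP ether of 30 at its ring D hydroxyl, racemic | C8CCCC(O8)Oc1cc(C=O)c(Oc2cc(C=O)cc(C=O)c2Oc3cc(C=O)c(Oc4cc(OCc6ccccc6)c(OCc6ccccc6)c(OCc6ccccc6)c4)c(C=O)c3)c(C=O)c1 | intermediate (not isolated)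
30 | DEFG phenol: 5-hydroxyisophthalaldehyde carrying at C2 the aryloxy group derived from 28 by loss of its phenolic hydrogen | Oc1cc(C=O)c(Oc2cc(C=O)cc(C=O)c2Oc3cc(C=O)c(Oc4cc(OCc6ccccc6)c(OCc6ccccc6)c(OCc6ccccc6)c4)c(C=O)c3)c(C=O)c1 | intermediate
31 | CDEFG THP ether: the THP ether of 32 at its ring C hydroxyl, racemic | C8CCCC(O8)Oc1cc(C=O)c(OCc6ccccc6)c(C=O)c1Oc2cc(C=O)c(Oc3cc(C=O)cc(C=O)c3Oc4cc(C=O)c(Oc5cc(OCc6ccccc6)c(OCc6ccccc6)c(OCc6ccccc6)c5)c(C=O)c4)c(C=O)c2 | intermediate (not isolated)
32 | CDEFG phenol: 2-(benzyloxy)-5-hydroxyisophthalaldehyde carrying at C4 the aryloxy group derived from 30 | Oc1cc(C=O)c(OCc6ccccc6)c(C=O)c1Oc2cc(C=O)c(Oc3cc(C=O)cc(C=O)c3Oc4cc(C=O)c(Oc5cc(OCc6ccccc6)c(OCc6ccccc6)c(OCc6ccccc6)c5)c(C=O)c4)c(C=O)c2 | intermediate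
33 | BCDEFG THP ether: the THP ether of 34 at its ring B hydroxyl, racemic | C8CCCC(O8)Oc1cc(C=O)c(Oc2cc(C=O)c(OCc6ccccc6)c(C=O)c2Oc3cc(C=O)c(Oc4cc(C=O)cc(C=O)c4Oc5cc(C=O)c(Oc7cc(OCc6ccccc6)c(OCc6ccccc6)c(OCc6ccccc6)c7)c(C=O)c5)c(C=O)c3)c(C=O)c1 | intermediate (not isolated)
34 | BCDEFG phenol: 5-hydroxyisophthalaldehyde carrying at C2 the aryloxy group derived from 32 | Oc1cc(C=O)c(Oc2cc(C=O)c(OCc6ccccc6)c(C=O)c2Oc3cc(C=O)c(Oc4cc(C=O)cc(C=O)c4Oc5cc(C=O)c(Oc7cc(OCc6ccccc6)c(OCc6ccccc6)c(OCc6ccccc6)c7)c(C=O)c5)c(C=O)c3)c(C=O)c1 | intermediate
35 | heptamer dodeca-aldehyde with five benzyl ethers: 5-(benzyloxy)isophthalaldehyde carrying at C2 the aryloxy group derived from 34 | c6ccccc6COc1cc(C=O)c(Oc2cc(C=O)c(Oc3cc(C=O)c(OCc6ccccc6)c(C=O)c3Oc3cc(C=O)c(Oc4cc(C=O)cc(C=O)c4Oc4cc(C=O)c(Oc5cc(OCc6ccccc6)c(OCc6ccccc6)c(OCc6ccccc6)c5)c(C=O)c4)c(C=O)c3)c(C=O)c2)c(C=O)c1 | intermediate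
36 | heptamer dodecaformate: 35 with each CHO replaced by OCHO | c6ccccc6COc1cc(OC=O)c(Oc2cc(OC=O)c(Oc3cc(OC=O)c(OCc6ccccc6)c(OC=O)c3Oc3cc(OC=O)c(Oc4cc(OC=O)cc(OC=O)c4Oc4cc(OC=O)c(Oc5cc(OCc6ccccc6)c(OCc6ccccc6)c(OCc6ccccc6)c5)c(OC=O)c4)c(OC=O)c3)c(OC=O)c2)c(OC=O)c1 | intermediate (not isolated)
37 | heptamer dodecaphenol with five benzyl ethers: 35 with each CHO replaced by OH | c6ccccc6COc1cc(O)c(Oc2cc(O)c(Oc3cc(O)c(OCc6ccccc6)c(O)c3Oc3cc(O)c(Oc4cc(O)cc(O)c4Oc4cc(O)c(Oc5cc(OCc6ccccc6)c(OCc6ccccc6)c(OCc6ccccc6)c5)c(O)c4)c(O)c3)c(O)c2)c(O)c1 | intermediate
38 | CNP0351377.0, heptamer with seventeen hydroxyls | Oc1cc(O)c(Oc2cc(O)c(Oc3cc(O)c(O)c(O)c3Oc3cc(O)c(Oc4cc(O)cc(O)c4Oc4cc(O)c(Oc5cc(O)c(O)c(O)c5)c(O)c4)c(O)c3)c(O)c2)c(O)c1 | target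

## Step count and least certain steps

Total step count: 23. Longest linear sequence: 12 steps (steps 1, 2, 3, 4, then 16 to 23; the branch through steps 6 to 10 and then 17 to 23 is equally long).

Step 22 (key step). The most likely failure is hydride instead of aryl migration at some of the twelve aldehydes, which would leave carboxylic acids. Each aldehyde sits on a ring that still carries a second electron-withdrawing group meta to it, so the ortho or para oxygen is the only driver. Oxidative attack on the electron-rich ring G under the large excess of peracid is the second risk. Fallback: from 35, the peracid would be replaced by 30% hydrogen peroxide activated by a catalytic diaryl diselenide (bis(2-nitrophenyl) diselenide) in CH2Cl2. The oxidant is then an areneperseleninic acid, which is known to favour formate formation from benzaldehydes of modest electron density and needs no large excess of an electrophilic peracid. This would give 36, and the same methanolysis returns to the route at 37. No new compound is involved.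

Step 20 (and, to a lesser degree, steps 18, 19 and 21). The most likely failure is trans-etherification: the phenoxide attacks one of the internal ether carbons, each activated by two formyl groups, and expels an aryloxide. This would scramble the sequence, and the more ethers the chain holds the more exposed it is. Fallback: from 32, all eight aldehydes would be converted with trimethyl orthoformate and catalytic TsOH in methanol into the octakis(dimethyl acetal) of the CDEFG phenol F1. Its internal ethers are no longer activated and its phenoxide is more nucleophilic. Coupling with 6 under the same carbonate conditions would give the acetal-protected BCDEFG THP ether F2. Aqueous HCl in THF would then cleave the eight acetals and the THP group together and return to the route at 34.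

Step 11. The most likely failure is stalling after the first formylation, because the first formyl group deactivates the ring and the second site lies between the hydroxyl and fluorine. Fallback: from 17, base-mediated bis-hydroxymethylation with aqueous formaldehyde and NaOH would give 3-fluoro-2,6-bis(hydroxymethyl)-4-methoxyphenol F3. Oxidation of its two benzylic alcohols with MnO2 returns to the route at 18.

Step 2 (the same applies to step 8). The most likely failure is incomplete or excessive bromination, giving tri- and pentabromide mixtures, together with some nuclear bromination. Fallback: from 2, bromination would be limited to one bromine per methyl group (2.1 equiv NBS), giving 3,5-bis(bromomethyl)-4-fluorophenyl acetate F4. Oxidation with N-methylmorpholine N-oxide in acetonitrile would give the dialdehyde 4, and acid hydrolysis of the acetate returns to the route at 5.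

Step 6. The most likely failure is competing benzylic metalation or loss of metal fluoride from the ortho-fluoroaryl metal (aryne formation) if the temperature rises. Fallback: from 8, a sterically controlled C–H borylation with B2pin2, [Ir(OMe)(cod)]2 and 4,4′-di-tert-butyl-2,2′-bipyridine would give the pinacol boronate 2-(2-fluoro-3,5-dimethylphenyl)-4,4,5,5-tetramethyl-1,3,2-dioxaborolane F5. The C–H next to fluorine is the only one without an ortho methyl group. Oxidation with hydrogen peroxide returns to the route at 11.

## Further compounds

F0 | step 22 | none | none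
F1 | step 20 | octakis(dimethyl acetal) of the CDEFG phenol 32 | Oc1cc(C(OC)OC)c(OCc6ccccc6)c(C(OC)OC)c1Oc2cc(C(OC)OC)c(Oc3cc(C(OC)OC)cc(C(OC)OC)c3Oc4cc(C(OC)OC)c(Oc5cc(OCc6ccccc6)c(OCc6ccccc6)c(OCc6ccccc6)c5)c(C(OC)OC)c4)c(C(OC)OC)c2
F2 | step 20 | acetal-protected BCDEFG THP ether (ring B dialdehyde, rings C to F as dimethyl acetals), racemic | C8CCCC(O8)Oc1cc(C=O)c(Oc2cc(C(OC)OC)c(OCc6ccccc6)c(C(OC)OC)c2Oc3cc(C(OC)OC)c(Oc4cc(C(OC)OC)cc(C(OC)OC)c4Oc5cc(C(OC)OC)c(Oc7cc(OCc6ccccc6)c(OCc6ccccc6)c(OCc6ccccc6)c7)c(C(OC)OC)c5)c(C(OC)OC)c3)c(C=O)c1
F3 | step 11 | 3-fluoro-2,6-bis(hydroxymethyl)-4-methoxyphenol | COc1cc(CO)c(O)c(CO)c1F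
F4 | step 2 | 3,5-bis(bromomethyl)-4-fluorophenyl acetate | CC(=O)Oc1cc(CBr)c(F)c(CBr)c1
F5 | step 6 | 2-(2-fluoro-3,5-dimethylphenyl)-4,4,5,5-tetramethyl-1,3,2-dioxaborolane | Cc1cc(C)c(F)c(B2OC(C)(C)C(C)(C)O2)c1
A1 | alternative 1 | heptamer with ring D as a dihydroxy diester and fifteen methyl ethers | COC(=O)c1c(O)c(Oc2cc(OC)cc(OC)c2Oc2cc(OC)c(Oc3cc(OC)c(OC)c(OC)c3)c(OC)c2)c(O)c(C(=O)OC)c1Oc1c(Oc2c(OC)cc(Oc3c(OC)cc(OC)cc3OC)cc2OC)cc(OC)c(OC)c1OC
A2 | alternative 1 | dimethyl 3-aryloxyglutaconate carrying rings A to C (alkene geometry not defined) | COC(=O)C=C(CC(=O)OC)Oc1c(Oc2c(OC)cc(Oc3c(OC)cc(OC)cc3OC)cc2OC)cc(OC)c(OC)c1OC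
A3 | alternative 1 | aryloxymalonyl dichloride carrying rings E to G | O=C(Cl)C(C(=O)Cl)Oc1cc(OC)cc(OC)c1Oc1cc(OC)c(Oc2cc(OC)c(OC)c(OC)c2)c(OC)c1
A4 | alternative 2 | heptamer with one free ring C hydroxyl and sixteen methyl ethers | Oc1cc(Oc2c(OC)cc(Oc3c(OC)cc(OC)cc3OC)cc2OC)c(Oc2cc(OC)c(Oc3cc(OC)cc(OC)c3Oc3cc(OC)c(Oc4cc(OC)c(OC)c(OC)c4)c(OC)c3)c(OC)c2)c(OC)c1OC
A5 | alternative 2 | 2-aryloxy-3,4-dimethoxycyclobut-2-en-1-one carrying rings D to G, racemic | O=C1C(Oc2cc(OC)c(Oc3cc(OC)cc(OC)c3Oc3cc(OC)c(Oc4cc(OC)c(OC)c(OC)c4)c(OC)c3)c(OC)c2)=C(OC)C1OC
A6 | alternative 2 | aryloxyacetylene carrying rings A and B | C#COc1c(OC)cc(Oc2c(OC)cc(OC)cc2OC)cc1OC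
A7 | alternative 3 | heptamer with ring G as 3,5-diethoxy-4-hydroxyphenyl and fourteen methyl ethers | CCOc1cc(Oc2c(OC)cc(Oc3c(Oc4c(OC)cc(Oc5c(Oc6c(OC)cc(Oc7c(OC)cc(OC)cc7OC)cc6OC)cc(OC)c(OC)c5OC)cc4OC)cc(OC)cc3OC)cc2OC)cc(OCC)c1O
A8 | alternative 3 | pentacarbonylchromium aryloxy[(E)-2-ethoxyvinyl]carbene carrying rings A to F | CCO/C=C/C(Oc2c(OC)cc(Oc3c(Oc4c(OC)cc(Oc5c(Oc6c(OC)cc(Oc7c(OC)cc(OC)cc7OC)cc6OC)cc(OC)c(OC)c5OC)cc4OC)cc(OC)cc3OC)cc2OC)=[Cr](=C=O)(=C=O)(=C=O)(=C=O)=C=O
A9 | alternative 3 | ethoxyacetylene | C#COCC
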